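**Structural features**

The target is an apigenin derivative. Benzene ring A is fused along C4a–C8a to the 4-pyranone ring C, the 4-hydroxyphenyl ring B sits on C2, and C8 carries a 2-carboxy-1-phenylethyl chain. The only stereocentre is the chain methine (R), bonded to C8, a phenyl ring, hydrogen and the CH2CO2H arm. It has no stereogenic neighbour, so its configuration must come from a catalyst and then be carried through untouched. Ring A is hexasubstituted (oxygen on C5, C7 and C8a, carbon on C4a and C8, hydrogen only on C6), and any route that closes ring C onto a C-alkylated phloroglucinol must tell two ortho oxygens apart or it also gives the 6-substituted isomer. Four points are fragile: the carboxyl group can lactonise onto the 7-hydroxyl under acidic or dehydrating conditions; the doubly benzylic methine on an electron-rich ring can be ionised or cleaved by strong acid; C6–H traps carbocations and formaldehyde; and the polyphenol oxidises in aerated base. The real difficulty is to put the chain on C8 only, in one configuration, and to finish without strong acid. The key step uses the 1,3,5-oxygen pattern of ring A: C5 to C8 have the oxidation pattern of a δ-substituted β-keto ester, and a 2-aryl-4-pyranone already holds O1, C8a and C4a. A four-carbon bis(silyloxy)diene added across a sulfinyl-activated C4a=C8a bond therefore completes ring A with the chain necessarily on C8.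

**Logic of the disconnections**

Flavone numbering is used for every atom that ends up in the chromone.

17 to 16. The two O–CH2Ph bonds (carboxyl oxygen and 4'-oxygen) are cut. Both groups leave together under neutral hydrogenolysis, so the last step uses no acid (no lactonisation onto the 7-hydroxyl, no carbocation or formaldehyde near C6) and no base. Nothing is gained in skeleton; the gain is a one-step, neutral end. The forward step must stop before the C2=C3 bond is reduced and needs 16 free of sulfur residues.

16 to 7 and 13. C8–C8a and C4a–C5 are cut, which opens ring A. The cut divides the molecule into a chiral open-chain half and an achiral heterocyclic half of similar size. It also removes the C6/C8 question, because O1 is bonded to C8a before ring A exists. The forward step needs the diene to add to C4a=C8a and not to C2=C3, with its substituted terminus on C8a, and needs sulfenic acid and methanol to leave so that the arene forms. The four transient ring stereocentres and the sulfur chirality are erased, so 13 can be racemic at sulfur.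

7 to 5 through 6. Two O–Si bonds are cut; 7 is the double silyl enol ether of 5. This replaces a labile diene by a storable β-keto ester. The forward steps need enolisation at the γ-carbon (future C8) in the presence of a second ester, and must leave the methine alone; the methine is not alpha to any carbonyl.

5 to 2. The C6–C7 bond (ketone carbon to the methylene of the keto ester) is cut, giving an acyl donor and a malonate half ester. This reduces the chiral half to a glutarate hemiester. The activation must not exchange the two carboxyl termini, which would racemise the compound, so a mild acyl imidazolide is used and no acid chloride.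

2 to 1. One acyl C–O bond is cut. The forward reaction is a catalytic desymmetrisation that sets the only stereocentre from an achiral, cheap anhydride. The alcohol must be primary, since a tertiary alcohol does not open the anhydride under this catalysis. The alcohol chosen becomes the carboxyl protecting group directly, so no protecting-group exchange is needed.

13 to 10 and 11. C2–C3 (carbon–carbon) and O1–C8a (carbon–oxygen) are cut, which opens ring C to a methyl ketone enolate and an aroyl chloride. The enolate must be C-acylated and the enol oxygen must then displace the amine at C8a. The 4'-oxygen carries the same benzyl group as the ester.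

10 to 9 to 8. C4a=C8a (aminomethylenation of the activated methylene) and C4–C4a (acylation of the sulfinyl carbanion) are cut, leading back to a purchased racemic sulfoxide. Each step must react only at the carbon flanked by sulfur and carbonyl.

**Other disconnections considered**

Alternative 1: The cut removes four carbons of the plain phenyl ring on the stereocentre (the ipso–ortho bond and the bond from the second alkyne carbon to the adjacent meta carbon). The precursors are the terminal alkyne methyl (3R)-3-[2-(benzyloxy)-4,6-dimethoxyphenyl]pent-4-ynoate A2 and buta-1,3-diene A3. In the forward step a low-valent cobalt catalyst made from CoBr2(dppe), zinc and ZnI2 would join A2 and A3 in a (4+2) sense, and DDQ would dehydrogenate the primary cycloadduct in the same pot to methyl (3R)-3-[2-(benzyloxy)-4,6-dimethoxyphenyl]-3-phenylpropanoate A1.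
- In its favour: the cobalt cycloaddition is a dependable method, A3 is symmetrical so there is no regiochemistry to control, ring A is bought complete, and no labile silyl diene is handled. On robustness of the key step itself this alternative is the better of the two.
- Against it: the ring it builds is the one part of the target that needs no synthesis, so the strategic step solves nothing. The quinone oxidant is a threat to the electron-rich, doubly benzylic methine (hydride abstraction would destroy the configuration). A1 still lacks ring C, and getting there requires acylation that distinguishes the two free ring positions, release of O1, flavone closure and removal of two aryl methyl ethers and a methyl ester with reagents such as BBr3. Those conditions invite lactonisation and isomerisation of the 8- to the 6-substituted flavone.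
- Comparison: both plans form an arene by cycloaddition and aromatisation. The chosen plan spends that step on the hexasubstituted ring A and fixes C8, and reaches the target one step later. The alternative would need five or more steps after A1.

Alternative 2: The cut removes C8a–C8 and C6–C7 of ring A. The third new bond, made by the Wolff shift of the methoxyvinyl group onto the former diazo carbon, is C4a–C5. The precursors are 1-diazo-3-methoxybut-3-en-2-one A5 and the siloxyalkyne tert-butyl (3R)-3-phenyl-5-[(triisopropylsilyl)oxy]pent-4-ynoate A6. Irradiation would turn A5 into a methoxyvinylketene, which adds (2+2) to A6. Four-electron opening of the cyclobutenone and six-electron closure would then give the phenol tert-butyl (3R)-3-{2-hydroxy-4-methoxy-6-[(triisopropylsilyl)oxy]phenyl}-3-phenylpropanoate A4.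
- In its favour: the regiochemistry follows from the mechanism, the three oxygens of ring A come out fully differentiated, and the conditions are neutral. On regiochemical certainty and on precedent for crowded resorcinols the alternative is equal to or better than the chosen key step, which relies on extending a chromone reaction to a monocyclic pyranone. It is equally gentle on the stereocentre.
- Against it: A6 needs ynolate chemistry on the chiral ester, A5 is a small and hazardous diazo ketone, and photochemistry limits scale. Above all, A4 has no ring C. C-acylation at C4a beside an acid-labile silyl ether and tert-butyl ester, flavone closure, demethylation at C5, desilylation and ester cleavage add about six operations, several of them acidic with a free hydroxyl next to the chain.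
- Comparison: both build ring A around C8. The chosen plan does it on a finished ring C and ends with one neutral step, so it is clearly shorter.

Alternative 3: The cut removes O1–C8a, C4a–C4 and O1–C2, so that ring C is assembled on an aryne of ring A. The precursors are the silylaryl triflate methyl (3R)-3-{2,4-dimethoxy-6-[(trifluoromethanesulfonyl)oxy]-5-(trimethylsilyl)phenyl}-3-phenylpropanoate A8 and 3-(4-methoxyphenyl)prop-2-ynoic acid A9. CsF would release the C4a–C8a aryne, the carboxylate of A9 would add through oxygen to C8a, and the C4a carbanion would take the acyl carbon. The resulting phenoxide would then close 6-endo onto the ynone to give methyl (3R)-3-[5,7-dimethoxy-2-(4-methoxyphenyl)-4-oxo-4H-chromen-8-yl]-3-phenylpropanoate A7.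
- In its favour: three bonds and the whole of ring C form in one flask, which is more bond formation per step than the chosen key step. The 5-methoxy group directs the oxygen nucleophile to C8a, and no sulfur or silyl diene is needed.
- Against it: A8 is a hexasubstituted benzene that already carries the stereocentre beside the triflate, and making it would take longer than both halves of the chosen plan. The bulky chain flanks C8a and opposes the attack that the methoxy group favours. The phenoxide could close 5-exo to an aurone. A7 carries three aryl methyl ethers and a methyl ester, and removing them needs BBr3 or hot mineral acid, under which lactonisation, 8-to-6 isomerisation and loss of configuration are the known dangers.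
- Comparison: both plans settle the position of O1, the alternative by electronic direction and the chosen plan by having the bond from the start, which is the safer. Overall the chosen plan is shorter and ends under neutral conditions.

Key step: step 8

Assumptions and remarks
- Assumption: compounds 1, 8 and 11 are purchased.
- Assumption: the quinine-derived catalyst of step 1 is taken to give the R hemiester 2. If the sense proves opposite, the quinidine-derived pseudoenantiomer is used and nothing else changes.
- Remark: 13 is racemic at sulfur and is written without a sulfur descriptor, because the sulfur chirality is destroyed in step 8.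
- Remark: the descriptor of the chain methine reads R in 2 to 6, S in 7 and 14, and R in 15 to 17. This reflects changes of CIP priority only; no bond at that carbon is touched after step 1.

**Route**

Step 1
Reactants: 1 the anhydride 3-phenylglutaric anhydride (4-phenyloxane-2,6-dione)
Product: 2 the hemiester (3R)-5-(benzyloxy)-5-oxo-3-phenylpentanoic acid
Conditions: BnOH (3 equiv), 3,5-bis(trifluoromethyl)benzenesulfonamide of 9-amino-9-deoxy-epi-quinine (10 mol%), MTBE, −20 °C; dilute HCl wash
Reagents that add atoms: benzyl alcohol, OCc1ccccc1
Why: Cinchona-catalysed desymmetrising alcoholysis of a prochiral cyclic anhydride; the quinuclidine nitrogen activates the alcohol while the sulfonamide N–H binds one of the two enantiotopic carbonyl groups, so the catalyst decides which carbonyl is opened and thereby sets the stereocentre; the enantiomeric purity can be raised by crystallising an amine salt.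

Step 2
Reactants: 2 the hemiester (3R)-5-(benzyloxy)-5-oxo-3-phenylpentanoic acid
Product: 5 the β-keto ester 7-benzyl 1-methyl (5R)-3-oxo-5-phenylheptanedioate, via acyl imidazolide 3 (not isolated), via acylmalonic half ester 4 (not isolated)
Conditions: 1,1'-carbonyldiimidazole (1.1 equiv), THF, rt; then KO2CCH2CO2Me (2 equiv), MgCl2 (1.5 equiv), Et3N (2 equiv), THF/MeCN, rt to 40 °C; 10% aqueous citric acid
Reagents that add atoms: potassium methyl malonate, COC(=O)CC(=O)[O-].[K+]
Why: Masamune–Brooks homologation (C-acylation of a magnesium malonate half ester by an acyl imidazolide, then decarboxylation); the neutral activation avoids the alkoxy migration that can exchange the two termini of a glutarate half ester, and the methine is not enolisable, so the configuration is kept.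

Step 3
Reactants: 5 the β-keto ester 7-benzyl 1-methyl (5R)-3-oxo-5-phenylheptanedioate
Product: 6 the silyl enol ether 7-benzyl 1-methyl (5R)-5-phenyl-3-[(trimethylsilyl)oxy]hept-2-enedioate (E/Z mixture)
Conditions: Me3SiCl (1.6 equiv), Et3N (1.8 equiv), toluene, rt, 48 h; filtration under argon; used crude
Reagents that add atoms: chlorotrimethylsilane, C[Si](C)(C)Cl
Why: O-silylation of the enol form of a β-keto ester with a weak amine base; the benzyl ester and the methine are not touched, and the alkene geometry is of no consequence.

Step 4
Reactants: 6 the silyl enol ether 7-benzyl 1-methyl (5R)-5-phenyl-3-[(trimethylsilyl)oxy]hept-2-enedioate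
Product: 7 benzyl (3S,4Z,6Z)-7-methoxy-3-phenyl-5,7-bis[(trimethylsilyl)oxy]hepta-4,6-dienoate
Conditions: LiN(iPr)2 (1.1 equiv), THF, −78 °C, 1 h; Me3SiCl (1.3 equiv), −78 °C to rt; pentane, filtration under argon; used at once
Reagents that add atoms: chlorotrimethylsilane, C[Si](C)(C)Cl
Why: γ-Deprotonation of the β-silyloxy enoate to the extended dienolate and O-silylation, the standard preparation of 1-alkoxy-1,3-bis(silyloxy)dienes; the vinylogous γ-hydrogen is more acidic than the alpha hydrogens of the isolated benzyl ester, the methine is not deprotonated, and the drawn geometry (chain trans to the diene) is the one expected but is not required for the arene.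

Step 5
Reactants: 8 methyl p-tolyl sulfoxide (racemic)
Product: 9 the β-keto sulfoxide 1-[(4-methylphenyl)sulfinyl]propan-2-one (racemic)
Conditions: 8 (2 equiv), LiN(iPr)2 (2 equiv), THF, −78 °C; EtOAc (1 equiv), −78 to 0 °C; aqueous NH4Cl; excess 8 recovered
Reagents that add atoms: ethyl acetate, CCOC(C)=O
Why: Claisen-type acylation of the α-sulfinyl carbanion by an ester; the second equivalent of carbanion deprotonates the product and so prevents a second addition.

Step 6
Reactants: 9 the β-keto sulfoxide 1-[(4-methylphenyl)sulfinyl]propan-2-one
Product: 10 the enaminone 4-(dimethylamino)-3-[(4-methylphenyl)sulfinyl]but-3-en-2-one (racemic at sulfur)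
Conditions: Me2NCH(OMe)2 (1.2 equiv), toluene, rt to 50 °C
Reagents that add atoms: N,N-dimethylformamide dimethyl acetal, COC(OC)N(C)C
Why: Condensation of an amide acetal with the methylene flanked by sulfinyl and carbonyl groups, which is far more acidic than the methyl group; no acid anhydride is present, so the sulfoxide is not drawn into Pummerer chemistry.

Step 7
Reactants: 10 the enaminone 4-(dimethylamino)-3-[(4-methylphenyl)sulfinyl]but-3-en-2-one; 11 4-(benzyloxy)benzoyl chloride
Product: 13 the pyranone 2-[4-(benzyloxy)phenyl]-5-[(4-methylphenyl)sulfinyl]-4H-pyran-4-one (racemic at sulfur), via enaminodione 12 (not isolated)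
Conditions: LiN(SiMe3)2 (2.1 equiv), THF, −78 °C; 11 (1 equiv), −78 to −40 °C; AcOH quench; then CF3CO2H (2 equiv), CH2Cl2, rt
Reagents that add atoms: none
Why: Kinetic deprotonation at the only enolisable position of the vinylogous amide (the methyl ketone), C-acylation by the acid chloride with the second equivalent of base taking up the acidic 1,3-diketone, then acid-promoted addition of the enol oxygen to the aminomethylene carbon with loss of dimethylamine (6-endo closure); this is the enaminone acylation and cyclisation route to 2-substituted 4-pyranones.

Step 8
Reactants: 7 benzyl (3S,4Z,6Z)-7-methoxy-3-phenyl-5,7-bis[(trimethylsilyl)oxy]hepta-4,6-dienoate; 13 the pyranone 2-[4-(benzyloxy)phenyl]-5-[(4-methylphenyl)sulfinyl]-4H-pyran-4-one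
Product: 16 benzyl (3R)-3-{2-[4-(benzyloxy)phenyl]-5,7-dihydroxy-4-oxo-4H-chromen-8-yl}-3-phenylpropanoate, via cycloadduct 14 (not isolated), via bis(trimethylsilyl) ether 15 (not isolated)
Conditions: 7 (1.5 equiv), toluene, rt, 24 h, then 80 °C, 3 h; then 1 M HCl, THF, 0 °C to rt, 30 min
Reagents that add atoms: none
Why: The electron-rich 1-methoxy-1,3-bis(silyloxy)diene 7 adds in a normal-electron-demand Diels–Alder reaction across C4a=C8a of 13, the nucleophilic diene terminus (future C8) bonding to the β-carbon C8a of the sulfinyl enone and the ketene acetal carbon (future C5) to C4a, either in one asynchronous (4+2) event or as a Mukaiyama–Michael addition followed by closure of the sulfinyl-stabilised enolate carbon C4a onto the carbonyl-level carbon C5; both paths give 14. Warming then brings about syn elimination of p-toluenesulfenic acid (C4a–S with the cis C8a–H), which restores C4a=C8a, and loss of methanol from C5 and C8 aromatises ring A to 15, whose two silyl ethers fall to dilute acid. The closest known reaction type is the Diels–Alder and aromatisation sequence of oxygenated silyloxydienes with 3-sulfinylchromones and sulfinylquinones, where the sulfinyl group is activating group and leaving group in the same way. Ring A is the one ring closed, by (4+2) cycloaddition, or in the stepwise reading by a 6-exo-trig closure of C4a onto C5. No new stereocentre survives: the four ring stereocentres of 14 and the sulfur chirality vanish on aromatisation, so racemic 13 and any endo/exo or facial mixture converge on one product, while the chain methine takes no part because the hydrogen lost is the one on C8. The step needs site selectivity (C4a=C8a and not C2=C3) and one orientation; both follow from the sulfinyl group, which makes C4a=C8a the more electron-poor double bond and C8a its electrophilic end, whereas C2=C3 carries the aryl group and no second acceptor, and since O1 is bonded to C8a from the start the chain can only arrive at C8. Heating before hydrolysis keeps C7 as its silyl enol ether until the sulfinyl group has left, which blocks retro-oxa-Michael opening of ring C, and acidic (not basic or fluoride) desilylation avoids a 7-phenoxide next to the benzyl ester.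

Step 9
Reactants: 16 benzyl (3R)-3-{2-[4-(benzyloxy)phenyl]-5,7-dihydroxy-4-oxo-4H-chromen-8-yl}-3-phenylpropanoate
Product: 17 (3R)-3-[5,7-dihydroxy-2-(4-hydroxyphenyl)-4-oxo-4H-chromen-8-yl]-3-phenylpropanoic acid
Conditions: H2 (1 atm), Pd/C (10 wt% palladium on carbon), EtOAc/THF, rt; filtration through Celite
Reagents that add atoms: none
Why: Hydrogenolysis of the benzyl ester and the aryl benzyl ether in one neutral operation; the C2=C3 bond of the pyranone is a vinylogous ester within a conjugated ring and is reduced much more slowly, and without acid or base there is no lactonisation onto the 7-hydroxyl and no path to epimerisation.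

**Compound list**

1 | 3-phenylglutaric anhydride (4-phenyloxane-2,6-dione) | O=C1CC(CC(=O)O1)c1ccccc1 | starting material
2 | (3R)-5-(benzyloxy)-5-oxo-3-phenylpentanoic acid | O=C(OCc1ccccc1)C[C@H](c1ccccc1)CC(=O)O | intermediate
3 | benzyl (3R)-5-(1H-imidazol-1-yl)-5-oxo-3-phenylpentanoate | O=C(OCc1ccccc1)C[C@H](c1ccccc1)CC(=O)n1ccnc1 | intermediate
4 | (5R)-7-(benzyloxy)-2-(methoxycarbonyl)-3,7-dioxo-5-phenylheptanoic acid (C2 configurationally labile) | O=C(OCc1ccccc1)C[C@H](c1ccccc1)CC(=O)C(C(=O)O)C(=O)OC | intermediate
5 | 7-benzyl 1-methyl (5R)-3-oxo-5-phenylheptanedioate | O=C(OCc1ccccc1)C[C@H](c1ccccc1)CC(=O)CC(=O)OC | intermediate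
6 | 7-benzyl 1-methyl (5R)-5-phenyl-3-[(trimethylsilyl)oxy]hept-2-enedioate (E/Z mixture) | O=C(OCc1ccccc1)C[C@H](c1ccccc1)CC(O[Si](C)(C)C)=CC(=O)OC | intermediate
7 | benzyl (3S,4Z,6Z)-7-methoxy-3-phenyl-5,7-bis[(trimethylsilyl)oxy]hepta-4,6-dienoate | O=C(OCc1ccccc1)C[C@H](c1ccccc1)/C=C(\O[Si](C)(C)C)/C=C(/OC)O[Si](C)(C)C | intermediate
8 | methyl p-tolyl sulfoxide (racemic) | CS(=O)c1ccc(C)cc1 | starting material
9 | 1-[(4-methylphenyl)sulfinyl]propan-2-one (racemic) | CC(=O)CS(=O)c1ccc(C)cc1 | intermediate
10 | 4-(dimethylamino)-3-[(4-methylphenyl)sulfinyl]but-3-en-2-one (racemic at sulfur) | CC(=O)C(=CN(C)C)S(=O)c1ccc(C)cc1 | intermediate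
11 | 4-(benzyloxy)benzoyl chloride | O=C(Cl)c1ccc(OCc2ccccc2)cc1 | starting material
12 | 1-[4-(benzyloxy)phenyl]-5-(dimethylamino)-4-[(4-methylphenyl)sulfinyl]pent-4-ene-1,3-dione | O=C(CC(=O)C(=CN(C)C)S(=O)c1ccc(C)cc1)c1ccc(OCc2ccccc2)cc1 | intermediate
13 | 2-[4-(benzyloxy)phenyl]-5-[(4-methylphenyl)sulfinyl]-4H-pyran-4-one (racemic at sulfur) | O=c1cc(-c2ccc(OCc3ccccc3)cc2)occ1S(=O)c1ccc(C)cc1 | intermediate
14 | benzyl (3S)-3-{2-[4-(benzyloxy)phenyl]-5-methoxy-4a-[(4-methylphenyl)sulfinyl]-4-oxo-5,7-bis[(trimethylsilyl)oxy]-4a,5,8,8a-tetrahydro-4H-chromen-8-yl}-3-phenylpropanoate (mixture of ring and sulfur stereoisomers) | COC1(O[Si](C)(C)C)C=C(O[Si](C)(C)C)C([C@H](CC(=O)OCc2ccccc2)c2ccccc2)C2OC(=CC(=O)C12S(=O)c1ccc(C)cc1)c1ccc(OCc2ccccc2)cc1 | intermediate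
15 | benzyl (3R)-3-{2-[4-(benzyloxy)phenyl]-4-oxo-5,7-bis[(trimethylsilyl)oxy]-4H-chromen-8-yl}-3-phenylpropanoate | O=C(OCc1ccccc1)C[C@H](c1ccccc1)c1c(O[Si](C)(C)C)cc(O[Si](C)(C)C)c2c(=O)cc(-c3ccc(OCc4ccccc4)cc3)oc12 | intermediate
16 | benzyl (3R)-3-{2-[4-(benzyloxy)phenyl]-5,7-dihydroxy-4-oxo-4H-chromen-8-yl}-3-phenylpropanoate | O=C(OCc1ccccc1)C[C@H](c1ccccc1)c1c(O)cc(O)c2c(=O)cc(-c3ccc(OCc4ccccc4)cc3)oc12 | intermediate
17 | (3R)-3-[5,7-dihydroxy-2-(4-hydroxyphenyl)-4-oxo-4H-chromen-8-yl]-3-phenylpropanoic acid | O=C(O)C[C@H](c1ccccc1)c1c(O)cc(O)c2c(=O)cc(-c3ccc(O)cc3)oc12 | target

**Step count and least certain steps**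

Total: 9 steps. Longest linear sequence: 6 steps (steps 1, 2, 3, 4, 8, 9); the pyranone branch (steps 5, 6, 7) joins at step 8.

Step 8 (key step). The most likely failure is too little dienophilic reactivity: the monocyclic pyranone is partly aromatic and the reacting diene terminus carries a branched substituent. Decay of the diene (protodesilylation by the sulfenic acid set free, silyl migration) could then outrun the cycloaddition. If the addition becomes stepwise, ring C could also open by retro-oxa-Michael before ring A is closed. The fallback changes the electrophile from the neutral pyranone to a cation and the bond formation from a thermal pericyclic event to a polar two-stage annulation. It sets out from 13, which is treated with Me3SiOTf (1.1 equiv, CH2Cl2, −78 °C) to give 2-[4-(benzyloxy)phenyl]-5-[(4-methylphenyl)sulfinyl]-4-[(trimethylsilyl)oxy]pyrylium trifluoromethanesulfonate F1. Diene 7 adds through its substituted terminus to the unsubstituted carbon next to the ring oxygen (C8a), and the 4-silyloxy enol ether so formed closes onto the oxocarbenium carbon C5 with release of Me3SiOTf. The fallback comes back to the route at 14, which is heated and hydrolysed to 16 as in step 8. Silyl triflate activation of 4-pyranones and chromones toward silyl enol ethers and bis(silyloxy)dienes at the carbon next to oxygen is established chemistry.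

Step 4. The risk is competing deprotonation alpha to the benzyl ester, whose kinetic acidity is not far from that of the γ-position, leading to incomplete or misplaced silylation. The fallback gives up amide-base deprotonation for soft enolisation. It sets out from 5, which is treated with Me3SiOTf (2.2 equiv) and Et3N (2.5 equiv) in Et2O at 0 °C; silylation at oxygen activates the 1,3-dicarbonyl unit and the amine removes first the central and then the γ-hydrogen, a mode established for 1,3-dicarbonyl compounds. An isolated ester is enolised far more slowly under these conditions. The fallback comes back to the route at 7 and makes no new compound.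

Step 7. The risks are self-condensation of the enaminone enolate on its own electrophilic aminomethylene carbon, O-acylation in place of C-acylation, and interference of the sulfinyl group (chelation of lithium, side reactions on acid treatment). The fallback carries sulfur at the sulfide level and oxidises last, which is the usual way to sulfinyl chromones. It sets out from 11 and purchased 1-[(4-methylphenyl)sulfanyl]propan-2-one F2. Condensation of F2 with Me2NCH(OMe)2 gives 4-(dimethylamino)-3-[(4-methylphenyl)sulfanyl]but-3-en-2-one F3. Acylation of F3 with 11 (LiN(SiMe3)2, THF, −78 °C) and acid cyclisation give 2-[4-(benzyloxy)phenyl]-5-[(4-methylphenyl)sulfanyl]-4H-pyran-4-one F4. Oxidation of F4 with 3-chloroperoxybenzoic acid (1 equiv, CH2Cl2, −20 °C) comes back to the route at 13.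

Step 1. The risks are a slower and less selective opening with benzyl alcohol than with methanol, and the unverified sense of induction. The fallback replaces catalytic desymmetrisation by classical resolution. It sets out from 1, which is opened with BnOH and catalytic 4-(dimethylamino)pyridine to racemic 5-(benzyloxy)-5-oxo-3-phenylpentanoic acid F5. The less soluble diastereomeric salt, 1-phenylethylammonium (3R)-5-(benzyloxy)-5-oxo-3-phenylpentanoate F6 (made from the amine enantiomer that crystallises with the R acid, as fixed by a two-run screen), is recrystallised and acidified, which comes back to the route at 2.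

**Further compounds**

F1 | step 8 | 2-[4-(benzyloxy)phenyl]-5-[(4-methylphenyl)sulfinyl]-4-[(trimethylsilyl)oxy]pyrylium trifluoromethanesulfonate | C[Si](C)(C)Oc1cc(-c2ccc(OCc3ccccc3)cc2)[o+]cc1S(=O)c1ccc(C)cc1.[O-]S(=O)(=O)C(F)(F)F
F0 | step 4 | none | none
F2 | step 7 | 1-[(4-methylphenyl)sulfanyl]propan-2-one | CC(=O)CSc1ccc(C)cc1
F3 | step 7 | 4-(dimethylamino)-3-[(4-methylphenyl)sulfanyl]but-3-en-2-one | CC(=O)C(=CN(C)C)Sc1ccc(C)cc1
F4 | step 7 | 2-[4-(benzyloxy)phenyl]-5-[(4-methylphenyl)sulfanyl]-4H-pyran-4-one | O=c1cc(-c2ccc(OCc3ccccc3)cc2)occ1Sc1ccc(C)cc1
F5 | step 1 | racemic 5-(benzyloxy)-5-oxo-3-phenylpentanoic acid | O=C(OCc1ccccc1)CC(c1ccccc1)CC(=O)O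
F6 | step 1 | 1-phenylethylammonium (3R)-5-(benzyloxy)-5-oxo-3-phenylpentanoate (one enantiomer of the amine, its stereocentre left unspecified in the SMILES) | CC([NH3+])c1ccccc1.O=C(OCc1ccccc1)C[C@H](c1ccccc1)CC(=O)[O-]
A1 | alternative 1 | methyl (3R)-3-[2-(benzyloxy)-4,6-dimethoxyphenyl]-3-phenylpropanoate | COC(=O)C[C@H](c1ccccc1)c1c(OCc2ccccc2)cc(OC)cc1OC
A2 | alternative 1 | methyl (3R)-3-[2-(benzyloxy)-4,6-dimethoxyphenyl]pent-4-ynoate | COC(=O)C[C@H](C#C)c1c(OCc2ccccc2)cc(OC)cc1OC
A3 | alternative 1 | buta-1,3-diene | C=CC=C
A4 | alternative 2 | tert-butyl (3R)-3-{2-hydroxy-4-methoxy-6-[(triisopropylsilyl)oxy]phenyl}-3-phenylpropanoate | CC(C)(C)OC(=O)C[C@H](c1ccccc1)c1c(O)cc(OC)cc1O[Si](C(C)C)(C(C)C)C(C)C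
A5 | alternative 2 | 1-diazo-3-methoxybut-3-en-2-one | C=C(OC)C(=O)C=[N+]=[N-]
A6 | alternative 2 | tert-butyl (3R)-3-phenyl-5-[(triisopropylsilyl)oxy]pent-4-ynoate | CC(C)(C)OC(=O)C[C@H](c1ccccc1)C#CO[Si](C(C)C)(C(C)C)C(C)C
A7 | alternative 3 | methyl (3R)-3-[5,7-dimethoxy-2-(4-methoxyphenyl)-4-oxo-4H-chromen-8-yl]-3-phenylpropanoate | COC(=O)C[C@H](c1ccccc1)c1c(OC)cc(OC)c2c(=O)cc(-c3ccc(OC)cc3)oc12
A8 | alternative 3 | methyl (3R)-3-{2,4-dimethoxy-6-[(trifluoromethanesulfonyl)oxy]-5-(trimethylsilyl)phenyl}-3-phenylpropanoate | COC(=O)C[C@H](c1ccccc1)c1c(OC)cc(OC)c([Si](C)(C)C)c1OS(=O)(=O)C(F)(F)F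
A9 | alternative 3 | 3-(4-methoxyphenyl)prop-2-ynoic acid | COc1ccc(cc1)C#CC(=O)O
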